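- Start from run alpha: its solid is down to 0.2% at 40.0 h, and you want to know what that says about the theta flask and its remedies.

| setting | theta | alpha | flask |
|---|---|---|---|
| solid substrate | 0.50 M | 0.25 M | 0.50 M |
| temperature | 40 °C | 46 °C | 40 °C |
| remark | the very flask that is asked about, followed so far | run made earlier |  |
| time |  |  | 8.0 d |

| run | time / h | target / % | solid substrate / % |
|---|---|---|---|
| theta | 30.0 | 6.7 | 50.4 |
| theta | 60.0 | 12.3 | 17.2 |
| theta | 96.0 | 16.1 | 0 |
| theta | 120 | 16.7 | 0 |
| theta | 144 | 16.0 | 0 |
| alpha | 4.00 | 1.3 | 82.1 |
| alpha | 10.0 | 5.5 | 58.2 |
| alpha | 20.0 | 11.1 | 23.6 |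
| alpha | 30.0 | 16.4 | 0.1 |
| alpha | 40.0 | 18.2 | 0.2 |

(readings scatter by 0.3 percentage points)
- given per volume of solution although it is solid: solid substrate
- target that was removed still counts
- the earlier runs were read with a standard deviation of 0.3 percentage points
- steps thought possible: target <-> isomer of the product C; isomer of the product A <-> isomer of the product B; starting material <-> target; solid substrate <-> starting material; target <-> isomer of the product A
- at the start none of the solid substrate is in solution
- violet: at 8.0 d take out 90% of the target then present, then wait 15 d
- ochre: at 8.0 d raise the temperature by 10 K, then wait 15 d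
- amber: change nothing and wait 15 d more
- target, in percent of the solid substrate first charged, at 8.0 d
- the remedy with the largest gain of target, or "none" below 2 percentage points (violet / ochre / amber / none)
- target present, with what was taken out counted in, in percent of the solid substrate first charged, after ochre
- target present, with what was taken out counted in, in percent of the solid substrate first charged, after amber

- The puzzle: alpha reads 18.2% target at 40.0 h, yet theta, though it has stood longer than alpha, reads 16.0% at 144 h, with its solid at 0%.
- Each step offered turns one molecule into one, so if they are first order, the charge cancels from the plateau shares once the solid is gone, and between the plateaus of theta and alpha temperature remains as the difference.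
- Call f the plateau share, the fraction of dissolved material that is target, which I take to be under thermodynamic control, not kinetic: as a reading, theta's last 3 points average 16.3%. So I expect that at 8.0 d, and after amber.
- Alpha was still rising, by 1.8 percentage points in its last step. If each further rise is half the one before, they add that much again, so I put alpha's plateau at 20.0%.
- Stretching the straight line from f to that plateau, from 6.00 K to 10 K, gives my estimate for ochre, 22.5%, a gain of 6.2 points.
- Violet, first round: refilling to f gains 15 points. Second round: the refill draws on a pool shrunk by what was taken, so I reckon a gain for theta of 12 points, more than my estimate for ochre.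
- The forecast gives 15% now, 7% after ochre, 11% after amber and violet as best, since “removal pulls the pool back through the equilibrium”.
- The theta flask gives 16.0% at 8.0 d and still 15.9% at 1920 h. Amber ends at 15.9%, a change of −0.06 points; ochre ends at 21.9%, gaining 5.9 points. The best remedy is violet, gaining 12 points, against the 12 points reckoned from f.

    target ⇌ isomer of the product C (K = 1.90, k = 6.00 × 10⁻⁴ /min, Ea = 105 kJ/mol, ΔH = −37.0 kJ/mol)
    isomer of the product A ⇌ isomer of the product B (K = 0.360, k = 0.0160 /min, Ea = 105 kJ/mol, ΔH = −66.0 kJ/mol)
    starting material ⇌ target (K = 2.50, k = 4.20 × 10⁻⁴ /min, Ea = 108 kJ/mol, ΔH = −20.0 kJ/mol)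
    solid substrate ⇌ starting material, rate k4*(cs4 - [starting material]) while solid is left; crystals form when [starting material] > cs4 (solubility = 0.360 M, k = 5.50 × 10⁻⁴ /min)
    target ⇌ isomer of the product A (K = 2.20, k = 0.00150 /min, Ea = 113 kJ/mol, ΔH = −28.0 kJ/mol)
    (constants at 40 °C)

- The neighbour flask charged with 2.0 M still has 48.8% solid at 192 h, so f on the dissolved rest gives 8.35%. The computed flask holds 7.95%.

The readings were computed from invented constants; scatter was added.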